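**Retrosynthetic overview**
1. Feature: ring A is the cycloheptane, numbered C1 (lactone-oxygen carbon), C2 (bears the lactone α-carbon), C3 (CH2), C4 (carbinol), C5 (methyl carbon), C6 and C7 (isovalerate carbon). C6 is a tertiary carbinol that carries the butenoyl carbonyl and adjoins oxygenated C7. With C7 at the ketone level this array is the retron of an α-ketol shift. The other six ring atoms (C7, C5, C4, C3, C2, C1), with the C5 methyl and the C2 three-carbon branch, are the skeleton of (R)-carvone.
2. Ring B (the α-methylene-γ-lactone) is opened to the C1 alcohol and a C2 isopropenyl group. The isovalerate and the E-butenoyl group go back to a C7 ketone and a C6 ester.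
3. Key disconnection, C5–C6: the cycloheptanone α-hydroxy ester comes from a 1-hydroxycyclohexyl α-keto ester by migration of C5 from C7 to C6.
4. The keto ester arm comes from ethyl diazoacetate and a cyclohexanone. Its C1, C4 and C5 centres are all set by β-face delivery (hydride to C1, H–B to C5/C4) on a temporary pinol-type iodoether made from 6-hydroxycarvone.
5. Ring order: carvone six-membered ring (chiral pool), then a temporary oxabicycle (made and reopened), then ring A by one-carbon enlargement, then ring B last.

Key step: step 11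

Remark on the chemistry: all intermediates keep the cycloheptane numbering (side chain C8–C10). α is the face of the C2 side chain and β the opposite face. The temporary C8 centre of 5–9 forms as a mixture and is erased in step 7, so it is left open in the SMILES.

**Step 1**
Reactants: 1 (R)-carvone
Product: 3 (5S,6S)-6-hydroxycarvone (C1 β-OH), via potassium dienolate 2 (not isolated)
Conditions: KN(SiMe3)2, THF, −78 °C; 2-(phenylsulfonyl)-3-phenyloxaziridine, −78 °C; AcOH quench
Reagents that add atoms: 2-(phenylsulfonyl)-3-phenyloxaziridine, O=S(=O)(N1OC1c1ccccc1)c1ccccc1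
Why: Kinetic α′-deprotonation followed by Davis oxidation of the cross-conjugated dienolate should place oxygen anti to the isopropenyl group, and the C1 configuration formed here is of no consequence because C1 becomes a ketone in step 4.

**Step 2**
Reactants: 3 (5S,6S)-6-hydroxycarvone
Product: 4 enediol (C7 α-OH; C1 β-OH)
Conditions: NaBH4, CeCl3·7H2O, MeOH, −20 °C
Reagents that add atoms: none
Why: Luche 1,2-reduction by axial hydride attack on the β face should give the equatorial C7 α-alcohol, cis to the isopropenyl group as in the reduction of carvone to cis-carveol, and only this epimer can cyclise in step 3.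

**Step 3**
Reactants: 4 enediol
Product: 5 iodoether alcohol 7-(iodomethyl)-4,7-dimethyl-6-oxabicyclo[3.2.1]oct-3-en-8-ol (C1 β-OH)
Conditions: I2, NaHCO3, MeCN, 0 °C, dark
Reagents that add atoms: iodine, II
Why: In this 5-exo Markovnikov iodoetherification, reversible iodine transfer to the alkenes is drained only by the C7 α-hydroxyl, the one oxygen that can reach C8, so one operation masks the C7 alcohol and the isopropenyl alkene and locks C7–O and C2–C8 diaxial.

**Step 4**
Reactants: 5 iodoether alcohol
Product: 6 bridged ketone 7-(iodomethyl)-4,7-dimethyl-6-oxabicyclo[3.2.1]oct-3-en-8-one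
Conditions: Dess–Martin periodinane, pyridine, CH2Cl2, 0 °C to rt
Reagents that add atoms: none
Why: Dess–Martin oxidation acts on the only free alcohol, and both α-carbons are bridgeheads that cannot enolise (Bredt strain), so C2 and C7 are safe and both C1 epimers from step 1 converge.

**Step 5**
Reactants: 6 bridged ketone
Product: 8 iodoether diol (C1 α-OH; C4 β-OH; C5 α-Me), via bis-boryl adduct 7 (not isolated)
Conditions: BH3·THF (excess), THF, 0 °C to rt; then NaBO3·4H2O, THF/H2O, rt
Reagents that add atoms: sodium perborate, [Na+].[Na+].O[B-]1(O)OO[B-](O)(O)OO1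
Why: Borane reduces the ketone and hydroborates the alkene in one operation; hydride should reach C1 from the β side (over the three-carbon bridge, antiperiplanar to C7–O and C2–C8, away from the C8 substituents) to give the C1 α-alcohol, while syn H–B addition to the exo β face with boron on the less substituted C4, then oxidation with retention, sets C4–OH β and C5–H β, so the C5 methyl is α and trans to the C4 oxygen.

**Step 6**
Reactants: 8 iodoether diol
Product: 9 bis-TBS iodoether
Conditions: TBSOTf, 2,6-lutidine, CH2Cl2, 0 °C to rt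
Reagents that add atoms: tert-butyldimethylsilyl triflate, CC(C)(C)[Si](C)(C)OS(=O)(=O)C(F)(F)F
Why: Silylation with the triflate and a non-nucleophilic base protects both secondary alcohols at once and avoids alkoxide conditions, under which the C1 oxygen might displace the nearby iodide.

**Step 7**
Reactants: 9 bis-TBS iodoether
Product: 10 cyclohexanol (C7 α-OH; isopropenyl restored)
Conditions: Zn dust, AcOH, EtOH, 60 °C
Reagents that add atoms: none
Why: In this Boord-type reductive β-elimination, zinc insertion into the C–I bond expels the β-alkoxide, which returns the isopropenyl group and the C7 alcohol without touching the ring stereocentres.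

**Step 8**
Reactants: 10 cyclohexanol
Product: 11 cyclohexanone (C1 α-OTBS; C2 α-isopropenyl; C4 β-OTBS; C5 α-Me)
Conditions: Dess–Martin periodinane, pyridine, CH2Cl2, 0 °C
Reagents that add atoms: none
Why: Buffered Dess–Martin oxidation works under non-enolising conditions, so the kinetically set C1 and C5 centres beside the new carbonyl are kept.

**Step 9**
Reactants: 11 cyclohexanone; 12 ethyl diazoacetate
Product: 14 α-diazo β-hydroxy ester (C7 α-OH; arm β), via ethyl lithiodiazoacetate 13 (not isolated)
Conditions: 11 + 12, THF, −78 °C, LiN(iPr)2 added dropwise; AcOH quench at −78 °C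
Reagents that add atoms: ethyl diazoacetate 12, CCOC(=O)C=[N+]=[N-]
Why: In this aldol-type addition of a lithiated diazo ester, 11 should adopt the chair with C1–OTBS, C4–OTBS and C5–Me equatorial and the isopropenyl group axial on the α face, which blocks the axial trajectory, so the nucleophile enters equatorially from the β face and sets C7 with the arm β and the hydroxyl α.

**Step 10**
Reactants: 14 α-diazo β-hydroxy ester
Product: 15 1-hydroxycyclohexyl α-keto ester (key precursor)
Conditions: dimethyldioxirane (1.0 equiv, titrated, acetone), CH2Cl2, −40 to 0 °C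
Reagents that add atoms: dimethyldioxirane, CC1(C)OO1
Why: In this known diazo-to-carbonyl oxidation, oxygen transfer to the nucleophilic diazo carbon with loss of N2 should outrun epoxidation of the hindered axial 1,1-disubstituted alkene when one titrated equivalent is used cold.

**Step 11**
Reactants: 15 1-hydroxycyclohexyl α-keto ester
Product: 16 cycloheptanone α-hydroxy ester (C7 ketone; C6 α-OH; C6 β-CO2Et)
Conditions: Sc(OTf)3 (10 mol %), 2,6-di-tert-butyl-4-methylpyridine (20 mol %), 4 Å MS, CH2Cl2 (0.01 M), 0 °C to rt
Reagents that add atoms: none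
Why: Proposed new method: Sc(OTf)3 should bind the C7 hydroxyl oxygen, the C6 keto oxygen and the ester carbonyl oxygen of 15 in two fused five-membered chelates, which raises the electrophilicity of C6 and holds O–C7–C6–O close to syn-periplanar, so that the C7–C5 σ bond overlaps with the C6 π* orbital and C5 shifts from C7 to C6 with retention while C7 becomes the ketone. The closest known reaction types are the α-ketol (acyloin) ring enlargement of 1-acylcycloalkanols and the Lewis-acid isomerisation of open-chain β-hydroxy α-keto esters to α-hydroxy β-keto esters, whereas a six-to-seven enlargement of a 1-hydroxycyclohexyl α-keto ester has not been shown. Ring A is closed not by cyclisation but by a suprafacial 1,2-shift that inserts C6 into the former C5–C7 bond, driven by exchange of the vicinal dicarbonyl for a β-keto ester and by release of the 1,3-diaxial contact between the C7 hydroxyl and the C2 isopropenyl group. The one new stereocentre, C6, is controlled by the C7 carbinol, because in the chelate C5 can reach only one face of the C6 carbonyl, which puts the C6 hydroxyl α (cis to the C5 methyl) and the ester β. The step needs migration of C5 and not of C1, and this rests on C1 carrying the σ-withdrawing silyloxy group, whose silicon-bound oxygen is a poor lone-pair donor, while C5 is a plain secondary alkyl carbon. The isopropenyl group stands 1,3-trans to the arm and cannot reach the activated keto ester for an ene reaction, and high dilution should suppress the intermolecular version.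

**Step 12**
Reactants: 16 cycloheptanone α-hydroxy ester
Product: 17 diol ester (C7 β-OH; C6 α-OH)
Conditions: Me4NBH(OAc)3, MeCN/AcOH, −30 °C
Reagents that add atoms: none
Why: In this hydroxyl-directed (Saksena–Evans type) reduction, the reagent exchanges acetate for the only free hydroxyl, the C6 α-OH, and delivers hydride to the adjacent carbonyl from the α face, which is also remote from the β ester, so C7–OH should come out β and trans to the C6 hydroxyl.

**Step 13**
Reactants: 17 diol ester
Product: 18 N-methoxy-N-methylamide
Conditions: MeNH(OMe)·HCl, iPrMgCl (excess), THF, −20 to 0 °C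
Reagents that add atoms: N,O-dimethylhydroxylamine hydrochloride, CNOC.Cl
Why: In this Weinreb amide formation by aminolysis with the magnesium amide, the α-hydroxy ester is activated by its neighbouring magnesium alkoxide, and no stereocentre is touched.

**Step 14**
Reactants: 18 N-methoxy-N-methylamide; 19 (E)-1-bromoprop-1-ene
Product: 21 enone diol (C6 E-but-2-enoyl), via (E)-prop-1-enyllithium 20 (not isolated)
Conditions: 19, t-BuLi (2 equiv per 19), Et2O, −78 °C; then 18, THF, −78 to −30 °C; AcOH quench at −78 °C
Reagents that add atoms: (E)-1-bromoprop-1-ene 19, C/C=C/Br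
Why: Halogen–lithium exchange keeps the E geometry and Weinreb ketone synthesis does not over-add, so the E-enone is released only on the cold acidic quench, and excess reagent covers the two hydroxyl protons.

**Step 15**
Reactants: 21 enone diol; 22 3-methylbutanoyl chloride
Product: 23 C7 isovalerate
Conditions: 22, pyridine, DMAP (cat.), CH2Cl2, 0 °C to rt
Reagents that add atoms: 3-methylbutanoyl chloride 22, CC(C)CC(Cl)=O
Why: DMAP-catalysed acylation should select the secondary C7 alcohol over the tertiary C6 alcohol on steric grounds.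

**Step 16**
Reactants: 23 C7 isovalerate
Product: 24 allylic alcohol (C2 side chain C(=CH2)CH2OH)
Conditions: SeO2 (cat.), t-BuOOH, CH2Cl2, 0 °C to rt
Reagents that add atoms: selenium dioxide (oxygen carrier), O=[Se]=O; tert-butyl hydroperoxide, CC(C)(C)OO
Why: SeO2 allylic oxidation (ene reaction, then 2,3-sigmatropic shift) should attack the electron-rich 1,1-disubstituted alkene and not the electron-poor enone, and should take the accessible methyl hydrogen and not C2–H, which is shielded by the C1 silyl ether.

**Step 17**
Reactants: 24 allylic alcohol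
Product: 25 tetraol monoester (free C1, C4, C6 and C10 hydroxyls)
Conditions: HF·pyridine, pyridine, THF, 0 °C to rt
Reagents that add atoms: none
Why: Fluoride desilylation in a mildly acidic medium frees C1–OH and C4–OH without base, which should avoid acyl migration from C7, retro-aldol cleavage and conjugate addition.

**Step 18**
Reactants: 25 tetraol monoester
Product: 28 CNP0186412.1, via hydroxy enal 26 (not isolated), via lactol 27 (not isolated)
Conditions: activated MnO2, CH2Cl2, rt
Reagents that add atoms: none
Why: MnO2 oxidises only the allylic primary alcohol, the enal is trapped by the cis C1 α-hydroxyl as a five-membered lactol (5-exo-trig closure of ring B), and this allylic hemiacetal is oxidised on to the α-methylene-γ-butyrolactone while the C4 and C6 alcohols stay untouched.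

**Compound list**
1 | (R)-carvone | CC1=CC[C@@H](C(C)=C)CC1=O | starting material
2 | potassium dienolate of carvone | CC1=CC[C@@H](C(C)=C)C=C1[O-].[K+] | intermediate (not isolated)
3 | (5S,6S)-6-hydroxycarvone | O[C@H]1[C@H](C(C)=C)CC=C(C)C1=O | intermediate
4 | 3-methyl-6-isopropenylcyclohex-3-ene-1,2-diol (C7 α-OH, C1 β-OH) | O[C@H]1[C@H](C(C)=C)CC=C(C)[C@@H]1O | intermediate
5 | 7-(iodomethyl)-4,7-dimethyl-6-oxabicyclo[3.2.1]oct-3-en-8-ol (C1 β-OH) | O[C@H]1[C@H]2CC=C(C)[C@@H]1OC2(C)CI | intermediate
6 | 7-(iodomethyl)-4,7-dimethyl-6-oxabicyclo[3.2.1]oct-3-en-8-one | O=C1[C@H]2CC=C(C)[C@@H]1OC2(C)CI | intermediate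
7 | C1-O-boryl, C4-boryl adduct | BO[C@@H]1[C@H]2C[C@@H](B)[C@H](C)[C@@H]1OC2(C)CI | intermediate (not isolated)
8 | 7-(iodomethyl)-4,7-dimethyl-6-oxabicyclo[3.2.1]octane-3,8-diol (C1 α-OH, C4 β-OH, C5 α-Me) | O[C@@H]1[C@H]2C[C@@H](O)[C@H](C)[C@@H]1OC2(C)CI | intermediate
9 | bis-TBS ether of 8 | CC(C)(C)[Si](C)(C)O[C@@H]1[C@H]2C[C@@H](O[Si](C)(C)C(C)(C)C)[C@H](C)[C@@H]1OC2(C)CI | intermediate
10 | cyclohexanol (C7 α-OH, C1 α-OTBS, C2 α-isopropenyl, C4 β-OTBS, C5 α-Me) | CC(C)(C)[Si](C)(C)O[C@@H]1[C@H](C(C)=C)C[C@@H](O[Si](C)(C)C(C)(C)C)[C@H](C)[C@@H]1O | intermediate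
11 | cyclohexanone from 10 | CC(C)(C)[Si](C)(C)O[C@@H]1[C@H](C(C)=C)C[C@@H](O[Si](C)(C)C(C)(C)C)[C@H](C)C1=O | intermediate
12 | ethyl diazoacetate | CCOC(=O)C=[N+]=[N-] | starting material
13 | ethyl lithiodiazoacetate | CCOC(=O)C([Li])=[N+]=[N-] | intermediate (not isolated)
14 | α-diazo β-hydroxy ester (C7 α-OH, arm β) | CC(C)(C)[Si](C)(C)O[C@@H]1[C@H](C(C)=C)C[C@@H](O[Si](C)(C)C(C)(C)C)[C@H](C)[C@@]1(O)C(=[N+]=[N-])C(=O)OCC | intermediate
15 | 1-hydroxycyclohexyl α-keto ester (key precursor) | CC(C)(C)[Si](C)(C)O[C@@H]1[C@H](C(C)=C)C[C@@H](O[Si](C)(C)C(C)(C)C)[C@H](C)[C@@]1(O)C(=O)C(=O)OCC | intermediate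
16 | cycloheptanone α-hydroxy ester (key product) | CC(C)(C)[Si](C)(C)O[C@@H]1[C@H](C(C)=C)C[C@@H](O[Si](C)(C)C(C)(C)C)[C@H](C)[C@@](O)(C(=O)OCC)C1=O | intermediate
17 | diol ester (C7 β-OH) | CC(C)(C)[Si](C)(C)O[C@@H]1[C@H](C(C)=C)C[C@@H](O[Si](C)(C)C(C)(C)C)[C@H](C)[C@@](O)(C(=O)OCC)[C@H]1O | intermediate
18 | N-methoxy-N-methylamide | CC(C)(C)[Si](C)(C)O[C@@H]1[C@H](C(C)=C)C[C@@H](O[Si](C)(C)C(C)(C)C)[C@H](C)[C@@](O)(C(=O)N(C)OC)[C@H]1O | intermediate
19 | (E)-1-bromoprop-1-ene | C/C=C/Br | starting material
20 | (E)-prop-1-enyllithium | C/C=C/[Li] | intermediate (not isolated)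
21 | enone diol | CC(C)(C)[Si](C)(C)O[C@@H]1[C@H](C(C)=C)C[C@@H](O[Si](C)(C)C(C)(C)C)[C@H](C)[C@@](O)(C(=O)/C=C/C)[C@H]1O | intermediate
22 | 3-methylbutanoyl chloride | CC(C)CC(Cl)=O | starting material
23 | C7 isovalerate | CC(C)(C)[Si](C)(C)O[C@@H]1[C@H](C(C)=C)C[C@@H](O[Si](C)(C)C(C)(C)C)[C@H](C)[C@@](O)(C(=O)/C=C/C)[C@H]1OC(=O)CC(C)C | intermediate
24 | allylic alcohol | CC(C)(C)[Si](C)(C)O[C@@H]1[C@H](C(=C)CO)C[C@@H](O[Si](C)(C)C(C)(C)C)[C@H](C)[C@@](O)(C(=O)/C=C/C)[C@H]1OC(=O)CC(C)C | intermediate
25 | tetraol monoester | O[C@@H]1[C@H](C(=C)CO)C[C@@H](O)[C@H](C)[C@@](O)(C(=O)/C=C/C)[C@H]1OC(=O)CC(C)C | intermediate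
26 | hydroxy enal | O[C@@H]1[C@H](C(=C)C=O)C[C@@H](O)[C@H](C)[C@@](O)(C(=O)/C=C/C)[C@H]1OC(=O)CC(C)C | intermediate (not isolated)
27 | lactol (anomeric mixture) | C=C1C(O)O[C@@H]2[C@H]1C[C@@H](O)[C@H](C)[C@@](O)(C(=O)/C=C/C)[C@H]2OC(=O)CC(C)C | intermediate (not isolated)
28 | CNP0186412.1 | C=C1C(=O)O[C@@H]2[C@H]1C[C@@H](O)[C@H](C)[C@@](O)(C(=O)/C=C/C)[C@H]2OC(=O)CC(C)C | target

**Total step count:** 18. **Longest linear sequence:** 18 steps (1 to 28).

**Steps most likely to fail**

Step 11 (labelled). Several processes could defeat it: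
- The equilibrium may not favour the seven-membered ring.
- C1 may migrate in competition with C5.
- The product may isomerise further by an ester shift between C6 and C7.
- C1 may epimerise next to the new ketone.

The fallback sets out from 14 and comes back at 16. Catalytic Rh2(OAc)4 in CH2Cl2 expels N2 from the diazo alcohol and triggers the known 1,2-alkyl shift to the carbenoid carbon (ring enlargement of cycloalkanone–diazoacetate adducts). This should give the ring-enlarged β-keto ester F1. The known α-hydroxylation of β-keto ester enolates follows, using KN(SiMe3)2 and then an N-sulfonyloxaziridine. If needed, an enantiopure camphor-derived oxaziridine can reinforce α-face delivery. This leads to 16, but the C7-to-C6 stereochemical relay is given up.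

Step 9. Addition to the doubly α-substituted ketone may be slow and reversible. Competing enolisation would erode C1 and C5 or eliminate the C4 silyloxy group. The fallback sets out from 11 and comes back at 15. The smaller and more reactive lithium enolate of ethyl acetate (LiN(iPr)2, EtOAc, THF, −78 °C) is added from the same β face to give the β-hydroxy ester F2. Its dianion (2 equiv LiN(iPr)2) is hydroxylated with the N-sulfonyloxaziridine to the α,β-dihydroxy ester F3, whose C6 epimers are of no consequence. Dess–Martin oxidation of the secondary alcohol then gives 15.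

Step 13. Aminolysis at the ester on fully substituted C6 may be sluggish, and retro-aldol opening of the magnesium alkoxide may compete on warming. The fallback sets out from 17 and comes back at 21.
- LiBH4 reduces the α-hydroxy ester to the triol F4.
- TEMPO/PhI(OAc)2 oxidises the primary alcohol selectively to the α-hydroxy aldehyde F5.
- Excess 20 adds to give the allylic alcohol F6, whose carbinol epimers are of no consequence.
- MnO2 oxidises only this allylic alcohol to 21.

**Further compounds**
F1 | step 11 | ring-enlarged β-keto ester (C6 enolisable) | CC(C)(C)[Si](C)(C)O[C@@H]1[C@H](C(C)=C)C[C@@H](O[Si](C)(C)C(C)(C)C)[C@H](C)C(C(=O)OCC)C1=O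
F2 | step 9 | β-hydroxy ester (C7 α-OH) | CC(C)(C)[Si](C)(C)O[C@@H]1[C@H](C(C)=C)C[C@@H](O[Si](C)(C)C(C)(C)C)[C@H](C)[C@@]1(O)CC(=O)OCC
F3 | step 9 | α,β-dihydroxy ester (C6 epimers) | CC(C)(C)[Si](C)(C)O[C@@H]1[C@H](C(C)=C)C[C@@H](O[Si](C)(C)C(C)(C)C)[C@H](C)[C@@]1(O)C(O)C(=O)OCC
F4 | step 13 | triol (C6 hydroxymethyl) | CC(C)(C)[Si](C)(C)O[C@@H]1[C@H](C(C)=C)C[C@@H](O[Si](C)(C)C(C)(C)C)[C@H](C)[C@@](O)(CO)[C@H]1O
F5 | step 13 | α-hydroxy aldehyde | CC(C)(C)[Si](C)(C)O[C@@H]1[C@H](C(C)=C)C[C@@H](O[Si](C)(C)C(C)(C)C)[C@H](C)[C@@](O)(C=O)[C@H]1O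
F6 | step 13 | allylic alcohol (carbinol epimers) | CC(C)(C)[Si](C)(C)O[C@@H]1[C@H](C(C)=C)C[C@@H](O[Si](C)(C)C(C)(C)C)[C@H](C)[C@@](O)(C(O)/C=C/C)[C@H]1O
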